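## Retrosynthetic overview

1. The target is (3R,3'R,6'R)-lutein 3-O-myristate 3'-O-palmitate. The polyene is cut at C11=C12 and C11'=C12' (two Wittig reactions) into a ring-A C15 phosphonium salt, the commercial C10 dialdehyde, and a ring-B C15 phosphonium salt that already carries the palmitate. The myristate is put on at the C25 aldehyde stage, so the two esters never compete.
2. Ring A (β-ring, C1–C6) is built first, from acyclic pieces, by an alkyne Diels–Alder reaction that forms C4–C5 and C1–C6 in one operation. The diene is the silyl dienol ether of mesityl oxide (C4=C3(OSi)–C2=C1Me2); the dienophile is but-2-ynal (C5≡C6 with the C5 methyl and C7).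
3. The enabling feature: in ring A the tetrasubstituted C5=C6 lies between C4H2 and the quaternary C1, 1,4 to the oxygen-bearing C3. With C3 at the enol-ether (ketone) level, ring A is a cyclohexa-1,4-diene, the retron of a diene plus alkyne cycloaddition, and the quaternary C1 rules out aromatization.
4. C3 is then set by a ketoreductase. Ring B (ε-ring, C1'–C6') is not formed but bought with racemic α-ionone, oxidized at C3', and set and resolved to 3'R,6'R by a second ketoreductase.

Key step: step 3

Assumption: carotenoid numbering is used throughout (ring A = β-ring with the myristate at C3; ring B = ε-ring with the palmitate at C3'), and each ketoreductase is taken from a commercial screening panel for the selectivity stated.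

## Route

Step 1
Reactants: 1 but-2-yn-1-ol
Product: 2 but-2-ynal
Conditions: MnO2 (activated, excess), CH2Cl2, rt; filtered, solvent exchanged to toluene, used at once
Reagents that add atoms: none
Why: Manganese dioxide oxidation of a propargylic alcohol should stop cleanly at the ynal, which is volatile and is therefore carried on in solution.

Step 2
Reactants: 3 mesityl oxide (4-methylpent-3-en-2-one)
Product: 5 tert-butyl(dimethyl)[(4-methylpenta-1,3-dien-2-yl)oxy]silane, via lithium dienolate 4 (not isolated)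
Conditions: LiN(i-Pr)2, THF, −78 °C; then TBSCl, DMPU, −78 → 0 °C
Reagents that add atoms: tert-butyl(chloro)dimethylsilane (TBSCl), CC(C)(C)[Si](C)(C)Cl
Why: Kinetic deprotonation of the enone at the α'-methyl group gives the cross-conjugated lithium dienolate, which is O-silylated to the 2-silyloxy-1,3-diene (silyl enol ether formation).

Step 3
Reactants: 5 tert-butyl(dimethyl)[(4-methylpenta-1,3-dien-2-yl)oxy]silane, 2 but-2-ynal
Product: 6 4-{[tert-butyl(dimethyl)silyl]oxy}-2,6,6-trimethylcyclohexa-1,4-diene-1-carbaldehyde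
Conditions: 2 (1.5 equiv), toluene, BHT (cat.), 100 °C, sealed tube
Reagents that add atoms: none
Why: This is a concerted but asynchronous normal-electron-demand [4+2] cycloaddition (Diels–Alder reaction) of the electron-rich 2-silyloxy diene with the ynal; the closest known type is the cycloaddition of 2-silyloxy-1,3-dienes with acetylenic aldehydes, ketones and esters to give cyclohexa-1,4-dienes. Ring A is closed in the intermolecular [4+2] mode: the diene termini C4 (CH2) and C1 (CMe2) are joined suprafacially to the alkyne carbons C5 and C6, so both ring bonds (C4–C5 and C1–C6) form in the one step. No stereocentre is created, because C1 carries two identical methyl groups and C3 stays sp2 as the silyl enol ether, a masked ketone that is reduced in step 5. The step needs regioselectivity: the 2-silyloxy group and the two terminal methyl groups both make the CH2 terminus the nucleophilic end, so it should bond to the electrophilic β-carbon of the ynal (the methyl-bearing carbon, C5) and place the formyl group on C6, next to the gem-dimethyl carbon and para to the oxygen. It also needs chemoselectivity for C≡C over C=O and over a 1,5-hydrogen shift of the diene, which the moderate temperature, the absence of Lewis acid and the reactivity of the ynal should secure; the rod-shaped alkyne has no endo or exo substituent to clash with the inward methyl group of the diene. The quaternary C1 makes aromatization of the 1,4-diene impossible, and the adduct already holds C5=C6, the gem-dimethyl carbon, the C3 oxygen and C7.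

Step 4
Reactants: 6 4-{[tert-butyl(dimethyl)silyl]oxy}-2,6,6-trimethylcyclohexa-1,4-diene-1-carbaldehyde
Product: 8 (3E)-4-(2,6,6-trimethyl-4-oxocyclohex-1-en-1-yl)but-3-en-2-one (3-oxo-β-ionone), via silyl enol ether enone 7 (not isolated)
Conditions: (MeO)2P(O)CH2C(O)CH3, NaH, THF, 0 °C → rt; then HF·pyridine, pyridine, 0 °C
Reagents that add atoms: dimethyl (2-oxopropyl)phosphonate, COP(=O)(OC)CC(C)=O
Why: E-selective Horner–Wadsworth–Emmons olefination of the hindered enal is run while the silyl enol ether masks the C3 ketone and holds C5=C6 in place, and buffered fluoride then frees the ketone by C-protonation at C2 without moving the double bond.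

Step 5
Reactants: 8 3-oxo-β-ionone
Product: 9 (3E)-4-[(4R)-4-hydroxy-2,6,6-trimethylcyclohex-1-en-1-yl]but-3-en-2-one ((3R)-3-hydroxy-β-ionone)
Conditions: ketoreductase (NADPH-dependent), NADP+ (cat.), i-PrOH, phosphate buffer pH 7, 30 °C
Reagents that add atoms: none
Why: Enzymatic carbonyl reduction by a ketoreductase (short-chain alcohol dehydrogenase) should take the unconjugated ring ketone and leave the shielded conjugated side-chain ketone, with hydride delivered in the active site to the Si face of C3 to give the 3R carbinol; the closely related 4-oxo group of 2,2,6-trimethylcyclohexane-1,4-dione is known to be reduced by such enzymes with high selectivity.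

Step 6
Reactants: 9 (3R)-3-hydroxy-β-ionone
Product: 10 (1E)-1-[(4R)-4-hydroxy-2,6,6-trimethylcyclohex-1-en-1-yl]-3-methylpenta-1,4-dien-3-ol (both epimers at the new carbinol carbon)
Conditions: CH2=CHMgBr (3 equiv), THF, −20 → 0 °C; aq. NH4Cl
Reagents that add atoms: vinylmagnesium bromide, C=C[Mg]Br
Why: Grignard 1,2-addition to the dienone follows deprotonation of the free hydroxyl; the new carbinol centre forms as both epimers, which does not matter because it is lost in step 7.

Step 7
Reactants: 10 the vinyl carbinol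
Product: 11 [(2E,4E)-5-[(4R)-4-hydroxy-2,6,6-trimethylcyclohex-1-en-1-yl]-3-methylpenta-2,4-dien-1-yl]triphenylphosphonium bromide
Conditions: PPh3·HBr, MeOH, rt; crystallization
Reagents that add atoms: triphenylphosphine hydrobromide, [Br-].c1ccccc1[PH+](c1ccccc1)c1ccccc1
Why: Acid-induced ionization of the tertiary bis-allylic alcohol and capture of the pentadienyl cation by PPh3 at the primary terminus (allylic transposition, SN1') should give the C15 phosphonium salt, all-E after crystallization, while the secondary homoallylic C3 hydroxyl does not ionize.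

Step 8
Reactants: 11 ring-A C15 phosphonium bromide, 12 (2E,4E,6E)-2,7-dimethylocta-2,4,6-trienedial (3 equiv)
Product: 15 (3R)-3-hydroxy-12'-apo-β-caroten-12'-al, via phosphorus ylide 13 (not isolated), via 11Z isomer 14 (not isolated)
Conditions: 1,2-epoxybutane, EtOH, reflux; chromatography, crystallization
Reagents that add atoms: none
Why: Wittig olefination with the ylide generated by the epoxide–bromide method should give mono-olefination because the dialdehyde is in excess, and the hindered 11Z portion should equilibrate to the all-E aldehyde at reflux.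

Step 9
Reactants: 15 (3R)-3-hydroxy-12'-apo-β-caroten-12'-al
Product: 16 (3R)-3-(tetradecanoyloxy)-12'-apo-β-caroten-12'-al
Conditions: C13H27COCl, pyridine, DMAP (cat.), CH2Cl2, 0 °C → rt
Reagents that add atoms: tetradecanoyl chloride (myristoyl chloride), CCCCCCCCCCCCCC(=O)Cl
Why: Acylation of the secondary alcohol by the acid chloride (nucleophilic acyl substitution) leaves the aldehyde, the polyene and the C3 configuration untouched.

Step 10
Reactants: 17 racemic α-ionone ((3E)-4-(2,6,6-trimethylcyclohex-2-en-1-yl)but-3-en-2-one)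
Product: 18 racemic 2-methyl-2-[(E)-2-(2,6,6-trimethylcyclohex-2-en-1-yl)ethenyl]-1,3-dioxolane
Conditions: ethylene glycol, HC(OEt)3, p-TsOH (cat.), rt
Reagents that add atoms: ethane-1,2-diol, OCCO
Why: Ketalization masks the side-chain ketone so that only the ring will carry a carbonyl group later, and the mild orthoformate-driven conditions should leave both double bonds in place.

Step 11
Reactants: 18 α-ionone ketal
Product: 19 racemic 3,5,5-trimethyl-4-[(E)-2-(2-methyl-1,3-dioxolan-2-yl)ethenyl]cyclohex-2-en-1-one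
Conditions: t-BuOOH (70% aq.), NaOCl (aq.), MeCN, 0 °C
Reagents that add atoms: tert-butyl hydroperoxide, CC(C)(C)OO
Why: Radical allylic oxidation by tert-butylperoxy radicals should attack the ring methylene C3', the only allylic CH2, and give the conjugated ring enone while the ketal survives the non-acidic medium.

Step 12
Reactants: 19 racemic 3'-oxo ketal
Product: 20 (1R,4R)-3,5,5-trimethyl-4-[(E)-2-(2-methyl-1,3-dioxolan-2-yl)ethenyl]cyclohex-2-en-1-ol
Conditions: ketoreductase (NADPH-dependent), NADP+ (cat.), i-PrOH, phosphate buffer pH 7, DMSO (5%), 30 °C, to about half conversion; chromatography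
Reagents that add atoms: none
Why: Enzymatic carbonyl reduction of a cyclohexenone by a ketoreductase, run as a kinetic resolution, should deliver hydride to the Si face of C3' of the 6'R enantiomer only, so the enzyme sets 3'R and selects 6'R (hydroxyl trans to the side chain) and the unreduced 6'S ketone is removed by chromatography.

Step 13
Reactants: 20 (3'R,6'R)-hydroxy ketal
Product: 21 (3E)-4-[(1R,4R)-4-hydroxy-2,6,6-trimethylcyclohex-2-en-1-yl]but-3-en-2-one ((3R,6R)-3-hydroxy-α-ionone)
Conditions: oxalic acid (cat.), THF–H2O, rt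
Reagents that add atoms: water, O
Why: Mild acid hydrolysis of the allylic dioxolane frees the side-chain ketone under conditions that should not ionize the ring allylic alcohol.

Step 14
Reactants: 21 (3R,6R)-3-hydroxy-α-ionone
Product: 22 (1R,4R)-4-[(1E)-3-hydroxy-3-methylpenta-1,4-dien-1-yl]-3,5,5-trimethylcyclohex-2-en-1-ol (both epimers at the new carbinol carbon)
Conditions: CH2=CHMgBr (3 equiv), THF, −20 → 0 °C; aq. NH4Cl
Reagents that add atoms: vinylmagnesium bromide, C=C[Mg]Br
Why: Grignard 1,2-addition to the enone is faster than deprotonation at C6', so the 6'R centre should be kept; the new carbinol centre is lost in step 16.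

Step 15
Reactants: 22 the ring-B diol
Product: 23 (1R,4R)-4-[(1E)-3-hydroxy-3-methylpenta-1,4-dien-1-yl]-3,5,5-trimethylcyclohex-2-en-1-yl hexadecanoate
Conditions: C15H31COCl (1.05 equiv), pyridine, CH2Cl2, −10 → 0 °C
Reagents that add atoms: hexadecanoyl chloride (palmitoyl chloride), CCCCCCCCCCCCCCCC(=O)Cl
Why: Acylation with an acid chloride in pyridine is selective for the secondary over the tertiary alcohol and proceeds with retention at C3'.

Step 16
Reactants: 23 the palmitate vinyl carbinol
Product: 24 [(2E,4E)-5-[(1R,4R)-4-(hexadecanoyloxy)-2,6,6-trimethylcyclohex-2-en-1-yl]-3-methylpenta-2,4-dien-1-yl]triphenylphosphonium bromide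
Conditions: PPh3·HBr (1.0 equiv), CH2Cl2, 0 °C
Reagents that add atoms: triphenylphosphine hydrobromide, [Br-].c1ccccc1[PH+](c1ccccc1)c1ccccc1
Why: The same SN1' phosphonium salt formation as in step 7 should occur at the tertiary bis-allylic alcohol, which ionizes far more readily than the less basic secondary allylic ester at C3'.

Step 17
Reactants: 24 ring-B C15 phosphonium bromide (1.1 equiv), 16 (3R)-3-(tetradecanoyloxy)-12'-apo-β-caroten-12'-al
Product: 27 (3R,3'R,6'R)-lutein 3-O-tetradecanoate 3'-O-hexadecanoate (CNP0230054.1), via phosphorus ylide 25 (not isolated), via 11'Z isomer 26 (not isolated)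
Conditions: NaN(SiMe3)2 (1.05 equiv), THF, −78 °C; then 16, −78 → 0 °C; then EtOAc, reflux; crystallization
Reagents that add atoms: none
Why: Wittig olefination with the ylide pre-formed at low temperature by a non-nucleophilic amide base should spare both esters, and the hindered 11'Z portion should isomerize thermally to the all-E polyene, which is purified by crystallization.

## Compound list

1 | but-2-yn-1-ol | CC#CCO | starting material
2 | but-2-ynal | CC#CC=O | intermediate
3 | mesityl oxide (4-methylpent-3-en-2-one) | CC(=O)C=C(C)C | starting material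
4 | lithium 4-methylpenta-1,3-dien-2-olate | [Li+].[O-]C(=C)C=C(C)C | intermediate
5 | tert-butyl(dimethyl)[(4-methylpenta-1,3-dien-2-yl)oxy]silane | C=C(O[Si](C)(C)C(C)(C)C)C=C(C)C | intermediate
6 | 4-{[tert-butyl(dimethyl)silyl]oxy}-2,6,6-trimethylcyclohexa-1,4-diene-1-carbaldehyde | O=CC1=C(C)CC(O[Si](C)(C)C(C)(C)C)=CC1(C)C | intermediate
7 | (3E)-4-(4-{[tert-butyl(dimethyl)silyl]oxy}-2,6,6-trimethylcyclohexa-1,4-dien-1-yl)but-3-en-2-one | CC(=O)/C=C/C1=C(C)CC(O[Si](C)(C)C(C)(C)C)=CC1(C)C | intermediate
8 | (3E)-4-(2,6,6-trimethyl-4-oxocyclohex-1-en-1-yl)but-3-en-2-one (3-oxo-β-ionone) | CC(=O)/C=C/C1=C(C)CC(=O)CC1(C)C | intermediate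
9 | (3E)-4-[(4R)-4-hydroxy-2,6,6-trimethylcyclohex-1-en-1-yl]but-3-en-2-one ((3R)-3-hydroxy-β-ionone) | CC(=O)/C=C/C1=C(C)C[C@@H](O)CC1(C)C | intermediate
10 | (1E)-1-[(4R)-4-hydroxy-2,6,6-trimethylcyclohex-1-en-1-yl]-3-methylpenta-1,4-dien-3-ol (both epimers at the pentadienol carbon) | C=CC(C)(O)/C=C/C1=C(C)C[C@@H](O)CC1(C)C | intermediate
11 | [(2E,4E)-5-[(4R)-4-hydroxy-2,6,6-trimethylcyclohex-1-en-1-yl]-3-methylpenta-2,4-dien-1-yl]triphenylphosphonium bromide | [Br-].c1ccccc1[P+](c1ccccc1)(c1ccccc1)C/C=C(C)/C=C/C1=C(C)C[C@@H](O)CC1(C)C | intermediate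
12 | (2E,4E,6E)-2,7-dimethylocta-2,4,6-trienedial (C10 dialdehyde) | O=C/C(C)=C/C=C/C=C(C)/C=O | starting material
13 | ylide of 11, [(2E,4E)-5-[(4R)-4-hydroxy-2,6,6-trimethylcyclohex-1-en-1-yl]-3-methylpenta-2,4-dien-1-ylidene]triphenylphosphorane | c1ccccc1P(c1ccccc1)(c1ccccc1)=C/C=C(C)/C=C/C1=C(C)C[C@@H](O)CC1(C)C | intermediate
14 | (3R,11Z)-3-hydroxy-12'-apo-β-caroten-12'-al (11Z isomer of 15) | O=C/C(C)=C/C=C/C=C(C)/C=C\C=C(C)\C=C\C1=C(C)C[C@@H](O)CC1(C)C | intermediate
15 | (3R)-3-hydroxy-12'-apo-β-caroten-12'-al, (2E,4E,6E,8E,10E,12E)-13-[(4R)-4-hydroxy-2,6,6-trimethylcyclohex-1-en-1-yl]-2,7,11-trimethyltrideca-2,4,6,8,10,12-hexaenal | O=C/C(C)=C/C=C/C=C(C)/C=C/C=C(C)/C=C/C1=C(C)C[C@@H](O)CC1(C)C | intermediate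
16 | (3R)-3-(tetradecanoyloxy)-12'-apo-β-caroten-12'-al | O=C/C(C)=C/C=C/C=C(C)/C=C/C=C(C)/C=C/C1=C(C)C[C@@H](OC(=O)CCCCCCCCCCCCC)CC1(C)C | intermediate
17 | racemic α-ionone, (3E)-4-(2,6,6-trimethylcyclohex-2-en-1-yl)but-3-en-2-one | CC(=O)/C=C/C1C(C)=CCCC1(C)C | starting material
18 | racemic 2-methyl-2-[(E)-2-(2,6,6-trimethylcyclohex-2-en-1-yl)ethenyl]-1,3-dioxolane | CC1(OCCO1)/C=C/C1C(C)=CCCC1(C)C | intermediate
19 | racemic 3,5,5-trimethyl-4-[(E)-2-(2-methyl-1,3-dioxolan-2-yl)ethenyl]cyclohex-2-en-1-one | CC1(OCCO1)/C=C/C1C(C)=CC(=O)CC1(C)C | intermediate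
20 | (1R,4R)-3,5,5-trimethyl-4-[(E)-2-(2-methyl-1,3-dioxolan-2-yl)ethenyl]cyclohex-2-en-1-ol | O[C@H]1C=C(C)[C@H](/C=C/C2(C)OCCO2)C(C)(C)C1 | intermediate
21 | (3E)-4-[(1R,4R)-4-hydroxy-2,6,6-trimethylcyclohex-2-en-1-yl]but-3-en-2-one ((3R,6R)-3-hydroxy-α-ionone) | O[C@H]1C=C(C)[C@H](/C=C/C(C)=O)C(C)(C)C1 | intermediate
22 | (1R,4R)-4-[(1E)-3-hydroxy-3-methylpenta-1,4-dien-1-yl]-3,5,5-trimethylcyclohex-2-en-1-ol (both epimers at the pentadienol carbon) | O[C@H]1C=C(C)[C@H](/C=C/C(C)(O)C=C)C(C)(C)C1 | intermediate
23 | (1R,4R)-4-[(1E)-3-hydroxy-3-methylpenta-1,4-dien-1-yl]-3,5,5-trimethylcyclohex-2-en-1-yl hexadecanoate | CCCCCCCCCCCCCCCC(=O)O[C@H]1C=C(C)[C@H](/C=C/C(C)(O)C=C)C(C)(C)C1 | intermediate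
24 | [(2E,4E)-5-[(1R,4R)-4-(hexadecanoyloxy)-2,6,6-trimethylcyclohex-2-en-1-yl]-3-methylpenta-2,4-dien-1-yl]triphenylphosphonium bromide | CCCCCCCCCCCCCCCC(=O)O[C@H]1C=C(C)[C@H](/C=C/C(C)=C/C[P+](c2ccccc2)(c2ccccc2)c2ccccc2)C(C)(C)C1.[Br-] | intermediate
25 | ylide of 24, (1R,4R)-3,5,5-trimethyl-4-[(1E,3E)-3-methyl-5-(triphenyl-λ5-phosphanylidene)penta-1,3-dien-1-yl]cyclohex-2-en-1-yl hexadecanoate | CCCCCCCCCCCCCCCC(=O)O[C@H]1C=C(C)[C@H](/C=C/C(C)=C/C=P(c2ccccc2)(c2ccccc2)c2ccccc2)C(C)(C)C1 | intermediate
26 | (3R,3'R,6'R,11'Z)-lutein 3-O-tetradecanoate 3'-O-hexadecanoate (11'Z isomer of 27) | CCCCCCCCCCCCCCCC(=O)O[C@H]1C=C(C)[C@H](\C=C\C(C)=C\C=C/C(C)=C/C=C/C=C(C)/C=C/C=C(C)/C=C/C2=C(C)C[C@@H](OC(=O)CCCCCCCCCCCCC)CC2(C)C)C(C)(C)C1 | intermediate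
27 | (3R,3'R,6'R)-β,ε-carotene-3,3'-diol 3-tetradecanoate 3'-hexadecanoate (lutein 3-O-myristate 3'-O-palmitate, CNP0230054.1) | CCCCCCCCCCCCCCCC(=O)O[C@H]1C=C(C)[C@H](/C=C/C(C)=C/C=C/C(C)=C/C=C/C=C(C)/C=C/C=C(C)/C=C/C2=C(C)C[C@@H](OC(=O)CCCCCCCCCCCCC)CC2(C)C)C(C)(C)C1 | target

## Summary

Total step count: 17.
Longest linear sequence: 9 steps (step 2 or step 1, then steps 3 to 9, then step 17); the ring-B branch is 8 steps (steps 10 to 16, then step 17).

The three steps most likely to fail:

**Step 3 (key cycloaddition).** The cycloaddition may be too slow at the gem-dimethyl terminus of the diene, so that the 1,5-hydrogen shift of the diene or oligomerization of the ynal takes over. The fallback sets out from 3 and comes back at 8, building ring A by annulation instead of cycloaddition. Mesityl oxide 3 is condensed with ethyl acetoacetate (ZnCl2, heptane–toluene, reflux; Michael addition then aldol condensation, a Robinson-type annulation) to racemic ethyl 2,6,6-trimethyl-4-oxocyclohex-2-ene-1-carboxylate F1. Ketalization with ethylene glycol (p-TsOH, toluene, water separator) moves the double bond into conjugation with the ester and gives ethyl 7,9,9-trimethyl-1,4-dioxaspiro[4.5]dec-7-ene-8-carboxylate F2. Reduction with LiAlH4 gives (7,9,9-trimethyl-1,4-dioxaspiro[4.5]dec-7-en-8-yl)methanol F3, and MnO2 oxidation gives 7,9,9-trimethyl-1,4-dioxaspiro[4.5]dec-7-ene-8-carbaldehyde F4. Horner–Wadsworth–Emmons olefination with dimethyl (2-oxopropyl)phosphonate gives (3E)-4-(7,9,9-trimethyl-1,4-dioxaspiro[4.5]dec-7-en-8-yl)but-3-en-2-one F5, whose ketal is hydrolysed with oxalic acid in wet THF to return at 8.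

**Step 5 (first ketoreductase).** The enzyme may discriminate poorly between the two CH2 flanks of the ring ketone, or the C5=C6 bond may migrate into conjugation with the ketone during the long aqueous incubation. The fallback sets out from 8 and comes back at 9, replacing asymmetric reduction by reduction and resolution. Compound 8 is reduced with NaBH4 in MeOH–CH2Cl2 at −78 °C (saturated ketone before conjugated ketone) to racemic (3E)-4-(4-hydroxy-2,6,6-trimethylcyclohex-1-en-1-yl)but-3-en-2-one F6. Lipase from Burkholderia cepacia with vinyl acetate should acetylate the R enantiomer (the gem-dimethyl flank acting as the large group) to (1R)-3,5,5-trimethyl-4-[(1E)-3-oxobut-1-en-1-yl]cyclohex-3-en-1-yl acetate F7, which is separated from the unreacted S alcohol and methanolysed (K2CO3, MeOH) to 9.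

**Step 4 (olefination of the dienal).** Proton abstraction at C4 of 6 (γ to the formyl group and allylic to the enol ether) by the phosphonate anion may compete with slow addition to the hindered aldehyde and cause double-bond migration. The fallback sets out from 6 and comes back at 7, replacing the olefination by aldol addition and elimination. The lithium enolate of acetone (LiN(i-Pr)2, acetone, THF, −78 °C) is added to 6, a fast kinetic 1,2-addition, to give racemic 4-hydroxy-4-(4-{[tert-butyl(dimethyl)silyl]oxy}-2,6,6-trimethylcyclohexa-1,4-dien-1-yl)butan-2-one F8. MsCl and Et3N convert it into 4-(4-{[tert-butyl(dimethyl)silyl]oxy}-2,6,6-trimethylcyclohexa-1,4-dien-1-yl)-4-(methanesulfonyloxy)butan-2-one F9, which eliminates in the flask to the E enone 7; 7 is then desilylated with HF·pyridine as in step 4.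

Further compounds
F1 | step 3 | racemic ethyl 2,6,6-trimethyl-4-oxocyclohex-2-ene-1-carboxylate | CCOC(=O)C1C(C)=CC(=O)CC1(C)C
F2 | step 3 | ethyl 7,9,9-trimethyl-1,4-dioxaspiro[4.5]dec-7-ene-8-carboxylate | CCOC(=O)C1=C(C)CC2(OCCO2)CC1(C)C
F3 | step 3 | (7,9,9-trimethyl-1,4-dioxaspiro[4.5]dec-7-en-8-yl)methanol | OCC1=C(C)CC2(OCCO2)CC1(C)C
F4 | step 3 | 7,9,9-trimethyl-1,4-dioxaspiro[4.5]dec-7-ene-8-carbaldehyde | O=CC1=C(C)CC2(OCCO2)CC1(C)C
F5 | step 3 | (3E)-4-(7,9,9-trimethyl-1,4-dioxaspiro[4.5]dec-7-en-8-yl)but-3-en-2-one | CC(=O)/C=C/C1=C(C)CC2(OCCO2)CC1(C)C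
F6 | step 5 | racemic (3E)-4-(4-hydroxy-2,6,6-trimethylcyclohex-1-en-1-yl)but-3-en-2-one | CC(=O)/C=C/C1=C(C)CC(O)CC1(C)C
F7 | step 5 | (1R)-3,5,5-trimethyl-4-[(1E)-3-oxobut-1-en-1-yl]cyclohex-3-en-1-yl acetate | CC(=O)/C=C/C1=C(C)C[C@@H](OC(C)=O)CC1(C)C
F8 | step 4 | racemic 4-hydroxy-4-(4-{[tert-butyl(dimethyl)silyl]oxy}-2,6,6-trimethylcyclohexa-1,4-dien-1-yl)butan-2-one | CC(=O)CC(O)C1=C(C)CC(O[Si](C)(C)C(C)(C)C)=CC1(C)C
F9 | step 4 | racemic 4-(4-{[tert-butyl(dimethyl)silyl]oxy}-2,6,6-trimethylcyclohexa-1,4-dien-1-yl)-4-(methanesulfonyloxy)butan-2-one | CC(=O)CC(OS(C)(=O)=O)C1=C(C)CC(O[Si](C)(C)C(C)(C)C)=CC1(C)C
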